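A direct plan would acylate a benzyl-oxazolidinone with a protected 2,4-dioxygenated phenylacetic acid to the imide A1 and add the boron enolate of A1 to the bromo-salicylaldehyde A2, which would give the syn-aldol adduct A3. It would then strip the benzylic hydroxyl with silane and acid, cleave the auxiliary, close ring C by Mitsunobu etherification, build ring D by propargyl Claisen rearrangement and last couple the prenyl group to the aryl bromide A4.
Its weakest steps would be:
(a) the aldol addition with the deoxygenation that follows: it would need about eight steps of protection and homologation before any bond of the core forms, would consume a stoichiometric auxiliary, and would make a C4 carbinol only to ionise it next to an epimerisable α-aryl centre;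
(b) the prenyl transfer from tin at 100 °C on the most advanced intermediate, where reaction through either allyl terminus or protodebromination would cost the most precious material;
(c) the 145 °C Claisen step and the Lewis-acid debenzylation before it, which would expose the finished stereocentre and both silyl ethers to harsh conditions late in the route.

New plan.
The retrosynthesis cuts the C3–C1′ bond together with one C4–H bond, which divides the target into an achiral 2H-chromene (rings A and C, prenyl in place) and an 8-bromo-2,2-dimethylchromene (rings B and D).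
Ring C arises in step 3 as a flat 2H-chromene and ring D in step 6, each in its own branch; the isoflavan core exists only once the halves are joined by an enantioselective reductive Heck hydroarylation.
The enabling feature is that C3 is homobenzylic to ring A through C4: C3=C4 of the chromene is a styrene, so aryl goes to C3 and palladium to benzylic C4, where C4a is aromatic and the C3 hydrogen is anti, so β-hydride loss does not compete with hydride capture.
No auxiliary is used, no C4 oxygen has to be removed and no ring is closed on a chiral intermediate; prenyl and ring D are in place before the key step, and only desilylation follows it.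

Key step: step 7

Assumption: the sense of induction in step 7 cannot be predicted with confidence; the ligand antipode that gives the (3R) product is to be fixed in a trial run and is written here simply as Xyl-SDP(O), the mono-oxide of 7,7′-bis[bis(3,5-dimethylphenyl)phosphino]-1,1′-spirobiindane.

Step 1
Reactants: 1 5-bromo-2,4-dihydroxybenzaldehyde
Product: 2 5-bromo-2-hydroxy-4-(triisopropylsilyloxy)benzaldehyde
Conditions: i-Pr3SiCl (1.05 equiv), imidazole (2.2 equiv), CH2Cl2, 0 °C → rt
Reagents that add atoms: triisopropylsilyl chloride, CC(C)[Si](Cl)(C(C)C)C(C)C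
Why: Selective silyl ether formation, because the 2-hydroxyl is locked in a hydrogen bond to the aldehyde and only the free, more acidic 4-hydroxyl should react.

Step 2
Reactants: 2 5-bromo-2-hydroxy-4-(triisopropylsilyloxy)benzaldehyde
Product: 3 2-hydroxy-5-(3-methylbut-2-en-1-yl)-4-(triisopropylsilyloxy)benzaldehyde
Conditions: Bu3SnCH2CH=CMe2 (1.5 equiv), Pd(PPh3)4 (5 mol %), toluene, 100 °C
Reagents that add atoms: tributyl(3-methylbut-2-en-1-yl)stannane, CCCC[Sn](CCCC)(CCCC)CC=C(C)C
Why: Stille coupling under neutral, fluoride-free conditions should place the prenyl group on the carbon that carried bromine (reductive elimination at the less hindered allyl terminus), and any reverse-prenyl isomer would be removed here, at the stage of a cheap aldehyde.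

Step 3
Reactants: 3 2-hydroxy-5-(3-methylbut-2-en-1-yl)-4-(triisopropylsilyloxy)benzaldehyde
Product: 6 triisopropyl{[6-(3-methylbut-2-en-1-yl)-2H-chromen-7-yl]oxy}silane, via Petasis allylamine 4 (not isolated), via vinyl o-quinone methide 5 (not isolated)
Conditions: CH2=CHB(OBu)2 (1.5 equiv), Bn2NH (0.4 equiv), 1,4-dioxane, 90 °C
Reagents that add atoms: dibutyl vinylboronate, C=CB(OCCCC)OCCCC
Why: Amine-catalysed Petasis borono-Mannich vinylation of the salicylaldehyde, followed in the same flask by loss of dibenzylamine to an o-quinone methide and oxa-6π electrocyclisation, should give the achiral 2H-chromene in which C4 is the old aldehyde carbon and C3 and C2 come from the vinyl group.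

Step 4
Reactants: 7 4-bromoresorcinol (4-bromobenzene-1,3-diol)
Product: 8 2-bromo-5-(tert-butyldiphenylsilyloxy)phenol
Conditions: t-BuPh2SiCl (1.0 equiv), imidazole (2.2 equiv), CH2Cl2, −20 → 0 °C
Reagents that add atoms: tert-butyl(chloro)diphenylsilane, CC(C)(C)[Si](Cl)(c1ccccc1)c1ccccc1
Why: Regioselective silyl ether formation, in which the bulky silyl chloride should take the hydroxyl para to bromine because the other hydroxyl is flanked by bromine and held in an O–H···Br hydrogen bond.

Step 5
Reactants: 8 2-bromo-5-(tert-butyldiphenylsilyloxy)phenol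
Product: 9 1-bromo-4-(tert-butyldiphenylsilyloxy)-2-(2-methylbut-3-yn-2-yloxy)benzene
Conditions: 3-chloro-3-methylbut-1-yne (1.5 equiv), DBU (1.6 equiv), CuCl2·2H2O (1 mol %), MeCN, 0 °C → rt
Reagents that add atoms: 3-chloro-3-methylbut-1-yne, CC(C)(Cl)C#C
Why: Copper-catalysed O-propargylation of the only free phenol with the tertiary propargylic chloride, under conditions mild enough for the aryl silyl ether.

Step 6
Reactants: 9 1-bromo-4-(tert-butyldiphenylsilyloxy)-2-(2-methylbut-3-yn-2-yloxy)benzene
Product: 12 8-bromo-5-(tert-butyldiphenylsilyloxy)-2,2-dimethyl-2H-chromene, via allenylphenol 10 (not isolated), via dienone o-quinone methide 11 (not isolated)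
Conditions: o-xylene, 140 °C, sealed tube
Reagents that add atoms: none
Why: Aromatic propargyl Claisen rearrangement to the only free ortho carbon (the other carries bromine), then 1,5-hydrogen shift and oxa-6π electrocyclisation, should close ring D with unambiguous regiochemistry and leave the bromine at the future C1′.

Step 7
Reactants: 6 triisopropyl{[6-(3-methylbut-2-en-1-yl)-2H-chromen-7-yl]oxy}silane; 12 8-bromo-5-(tert-butyldiphenylsilyloxy)-2,2-dimethyl-2H-chromene
Product: 13 (3R)-3-[5-(tert-butyldiphenylsilyloxy)-2,2-dimethyl-2H-chromen-8-yl]-6-(3-methylbut-2-en-1-yl)-7-(triisopropylsilyloxy)chromane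
Conditions: 12 (1.0 equiv), 6 (1.3 equiv), Pd(dba)2 (5 mol %), Xyl-SDP(O) (6 mol %, the antipode that furnishes (3R)-13), HCO2Na (2 equiv), DMF/i-PrOH (9:1), 70 °C
Reagents that add atoms: none
Why: Proposed new method: the zerovalent palladium–ligand complex should add oxidatively to the C–Br bond of 12, the aryl–palladium should add syn across C3=C4 of 6 with aryl going to C3 and palladium to benzylic C4, and exchange of bromide for formate, loss of CO2 and C–H reductive elimination should then leave CH2 at C4 (reductive Heck hydroarylation). The closest known reactions are the Heck oxyarylation of 7-oxygenated 2H-chromenes with o-halophenols, which shows the same aryl-to-C3 regiochemistry, and enantioselective intermolecular Heck and reductive Heck reactions of aryl halides with cyclic alkenes under bisphosphine or bisphosphine mono-oxide ligands. No ring is closed: ring C is already present in 6 and rings B and D in 12, and the step forms only the C3–C1′ bond and one C4–H bond. C3 is the only new stereocentre and is set in the migratory insertion by the alkene face that the chiral ligand on palladium exposes to the aryl group; C4 ends as CH2, so no second centre and no diastereomer can arise. The step needs the alkylpalladium to be reduced instead of losing a β-hydrogen, which the substrate secures because the hydrogen on C3 is anti to palladium after syn addition and C4a is aromatic; it needs aryl delivery to C3, secured by benzylic stabilisation of palladium at C4 by ring A; and it needs C3=C4 of 6 to be chosen over the other two alkenes, secured because the ring D alkene is flanked by the gem-dimethyl carbon and the peri silyloxy group and the prenyl alkene is trisubstituted and unconjugated.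

Step 8
Reactants: 13 (3R)-3-[5-(tert-butyldiphenylsilyloxy)-2,2-dimethyl-2H-chromen-8-yl]-6-(3-methylbut-2-en-1-yl)-7-(triisopropylsilyloxy)chromane
Product: 14 (3R)-3-(5-hydroxy-2,2-dimethyl-2H-chromen-8-yl)-6-(3-methylbut-2-en-1-yl)chroman-7-ol
Conditions: Bu4NF (2.4 equiv), AcOH (2.4 equiv), THF, 0 °C → rt
Reagents that add atoms: none
Why: Fluoride-mediated cleavage of both aryl silyl ethers, buffered with acetic acid so that neither strong base nor acid is present, should free the two phenols without cyclisation of the prenyl group onto its neighbouring hydroxyl, without damage to the chromene and without touching the stereocentre.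

**Compound list**
1 | 5-bromo-2,4-dihydroxybenzaldehyde | O=Cc1cc(Br)c(O)cc1O | starting material
2 | 5-bromo-2-hydroxy-4-(triisopropylsilyloxy)benzaldehyde | O=Cc1cc(Br)c(O[Si](C(C)C)(C(C)C)C(C)C)cc1O | intermediate
3 | 2-hydroxy-5-(3-methylbut-2-en-1-yl)-4-(triisopropylsilyloxy)benzaldehyde | O=Cc1cc(CC=C(C)C)c(O[Si](C(C)C)(C(C)C)C(C)C)cc1O | intermediate
4 | 2-[1-(dibenzylamino)prop-2-en-1-yl]-4-(3-methylbut-2-en-1-yl)-5-(triisopropylsilyloxy)phenol (racemic) | C=CC(N(Cc1ccccc1)Cc1ccccc1)c1cc(CC=C(C)C)c(O[Si](C(C)C)(C(C)C)C(C)C)cc1O | intermediate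
5 | 4-(3-methylbut-2-en-1-yl)-6-(prop-2-en-1-ylidene)-3-(triisopropylsilyloxy)cyclohexa-2,4-dien-1-one | C=CC=C1C=C(CC=C(C)C)C(O[Si](C(C)C)(C(C)C)C(C)C)=CC1=O | intermediate
6 | triisopropyl{[6-(3-methylbut-2-en-1-yl)-2H-chromen-7-yl]oxy}silane | CC(C)=CCc1cc2C=CCOc2cc1O[Si](C(C)C)(C(C)C)C(C)C | intermediate
7 | 4-bromoresorcinol (4-bromobenzene-1,3-diol) | Oc1ccc(Br)c(O)c1 | starting material
8 | 2-bromo-5-(tert-butyldiphenylsilyloxy)phenol | Oc1cc(O[Si](c2ccccc2)(c2ccccc2)C(C)(C)C)ccc1Br | intermediate
9 | 1-bromo-4-(tert-butyldiphenylsilyloxy)-2-(2-methylbut-3-yn-2-yloxy)benzene | C#CC(C)(C)Oc1cc(O[Si](c2ccccc2)(c2ccccc2)C(C)(C)C)ccc1Br | intermediate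
10 | 6-bromo-3-(tert-butyldiphenylsilyloxy)-2-(3-methylbuta-1,2-dien-1-yl)phenol | Oc1c(Br)ccc(O[Si](c2ccccc2)(c2ccccc2)C(C)(C)C)c1C=C=C(C)C | intermediate
11 | 2-bromo-5-(tert-butyldiphenylsilyloxy)-6-(3-methylbut-2-en-1-ylidene)cyclohexa-2,4-dien-1-one | O=C1C(Br)=CC=C(O[Si](c2ccccc2)(c2ccccc2)C(C)(C)C)C1=CC=C(C)C | intermediate
12 | 8-bromo-5-(tert-butyldiphenylsilyloxy)-2,2-dimethyl-2H-chromene | CC1(C)C=Cc2c(O[Si](c3ccccc3)(c3ccccc3)C(C)(C)C)ccc(Br)c2O1 | intermediate
13 | (3R)-3-[5-(tert-butyldiphenylsilyloxy)-2,2-dimethyl-2H-chromen-8-yl]-6-(3-methylbut-2-en-1-yl)-7-(triisopropylsilyloxy)chromane | CC(C)=CCc1cc2c(cc1O[Si](C(C)C)(C(C)C)C(C)C)OC[C@@H](c1ccc(O[Si](c4ccccc4)(c4ccccc4)C(C)(C)C)c3c1OC(C)(C)C=C3)C2 | intermediate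
14 | (3R)-3-(5-hydroxy-2,2-dimethyl-2H-chromen-8-yl)-6-(3-methylbut-2-en-1-yl)chroman-7-ol | CC(C)=CCc1cc2c(cc1O)OC[C@@H](c1ccc(O)c3c1OC(C)(C)C=C3)C2 | target

Total step count: 8. Longest linear sequence: 5 steps (steps 1, 2, 3, 7, 8; the branch 4, 5, 6, 7, 8 is equally long).

Steps most likely to fail

Step 7 (proposed new method). Several things could go wrong. Formate might reduce the aryl–palladium before it inserts, which would only debrominate 12. The benzylic palladium might epimerise and lose a β-hydrogen to give the achiral isoflav-3-ene. Palladium hydride might isomerise 6 to its 4H-isomer. Facial discrimination in the insertion might be poor. The fallback uses known reaction types and sets out from 6 and 12. Copper-catalysed enantioselective hydroboration of the cyclic styrene 6 (B2pin2, CuCl, NaOt-Bu, a chiral bisphosphine such as DTBM-SEGPHOS, MeOH, THF) would put boron on C3 and hydrogen on C4 and give triisopropyl{[(3S)-6-(3-methylbut-2-en-1-yl)-3-(4,4,5,5-tetramethyl-1,3,2-dioxaborolan-2-yl)chroman-7-yl]oxy}silane F1. Bromine–lithium exchange on 12 (t-BuLi, 2 equiv, THF, −78 °C) would give [5-(tert-butyldiphenylsilyloxy)-2,2-dimethyl-2H-chromen-8-yl]lithium F2, which would add to F1 to form the lithium aryl(chroman-3-yl)pinacolatoborate F3. Oxidation of the electron-rich aryl ring of F3 with DDQ would trigger a stereoretentive 1,2-migration of the chromanyl group from boron to the aryl carbon and loss of boron. This comes back to the route at 13; the descriptor changes from S to R only because the priorities change.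

Step 3. The amine might cleave the silyl ether of the 4-silyloxy-substituted aldehyde or iminium ion, vinyl transfer to the electron-rich aldehyde might be slow, and the electron-rich chromene might oligomerise at 90 °C. The fallback sets out from 3 and closes ring C through the C3=C4 bond instead of the O1–C2 bond. Mitsunobu O-allylation (allyl alcohol, PPh3, DIAD, THF) would give 2-(allyloxy)-5-(3-methylbut-2-en-1-yl)-4-(triisopropylsilyloxy)benzaldehyde F4. Wittig methylenation (Ph3PCH3Br, KN(SiMe3)2, THF) would give 1-(allyloxy)-4-(3-methylbut-2-en-1-yl)-5-(triisopropylsilyloxy)-2-vinylbenzene F5. Ring-closing metathesis with the second-generation Grubbs catalyst (CH2Cl2, 40 °C) would then come back to the route at 6.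

Step 4. The two hydroxyls of 7 might not be told apart well enough: silylation next to bromine or double silylation would carry a regioisomer into the Claisen step. The fallback sets out from 1 and relies on chelation instead of steric hindrance. Copper-catalysed propargylation of the free 4-hydroxyl of 1 (3-chloro-3-methylbut-1-yne, DBU, CuCl2·2H2O, MeCN) would give 5-bromo-2-hydroxy-4-(2-methylbut-3-yn-2-yloxy)benzaldehyde F6. Thermal Claisen rearrangement and electrocyclisation at the only free ortho carbon (o-xylene, 140 °C) would give 8-bromo-5-hydroxy-2,2-dimethyl-2H-chromene-6-carbaldehyde F7. Silylation of the chelated hydroxyl (t-BuPh2SiCl, imidazole, DMAP, DMF, 50 °C) would give 8-bromo-5-(tert-butyldiphenylsilyloxy)-2,2-dimethyl-2H-chromene-6-carbaldehyde F8. Rhodium-catalysed decarbonylation of the aldehyde (RhCl3·3H2O, dppp, diglyme, reflux) would then come back to the route at 12.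

Further compounds
F1 | step 7 | triisopropyl{[(3S)-6-(3-methylbut-2-en-1-yl)-3-(4,4,5,5-tetramethyl-1,3,2-dioxaborolan-2-yl)chroman-7-yl]oxy}silane | CC(C)=CCc1cc2c(cc1O[Si](C(C)C)(C(C)C)C(C)C)OC[C@@H](B1OC(C)(C)C(C)(C)O1)C2
F2 | step 7 | [5-(tert-butyldiphenylsilyloxy)-2,2-dimethyl-2H-chromen-8-yl]lithium | [Li]c1ccc(O[Si](c2ccccc2)(c2ccccc2)C(C)(C)C)c2C=CC(C)(C)Oc12
F3 | step 7 | lithium [5-(tert-butyldiphenylsilyloxy)-2,2-dimethyl-2H-chromen-8-yl][(3S)-6-(3-methylbut-2-en-1-yl)-7-(triisopropylsilyloxy)chroman-3-yl](pinacolato)borate | [Li+].CC(C)=CCc1cc2c(cc1O[Si](C(C)C)(C(C)C)C(C)C)OC[C@@H]([B-]1(OC(C)(C)C(C)(C)O1)c1ccc(O[Si](c4ccccc4)(c4ccccc4)C(C)(C)C)c3c1OC(C)(C)C=C3)C2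
F4 | step 3 | 2-(allyloxy)-5-(3-methylbut-2-en-1-yl)-4-(triisopropylsilyloxy)benzaldehyde | O=Cc1cc(CC=C(C)C)c(O[Si](C(C)C)(C(C)C)C(C)C)cc1OCC=C
F5 | step 3 | 1-(allyloxy)-4-(3-methylbut-2-en-1-yl)-5-(triisopropylsilyloxy)-2-vinylbenzene | C=Cc1cc(CC=C(C)C)c(O[Si](C(C)C)(C(C)C)C(C)C)cc1OCC=C
F6 | step 4 | 5-bromo-2-hydroxy-4-(2-methylbut-3-yn-2-yloxy)benzaldehyde | O=Cc1cc(Br)c(OC(C)(C)C#C)cc1O
F7 | step 4 | 8-bromo-5-hydroxy-2,2-dimethyl-2H-chromene-6-carbaldehyde | O=Cc1cc(Br)c2OC(C)(C)C=Cc2c1O
F8 | step 4 | 8-bromo-5-(tert-butyldiphenylsilyloxy)-2,2-dimethyl-2H-chromene-6-carbaldehyde | O=Cc1cc(Br)c2OC(C)(C)C=Cc2c1O[Si](c3ccccc3)(c3ccccc3)C(C)(C)C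
A1 | direct plan | (S)-4-benzyl-3-{2-[2-(benzyloxy)-4-(triisopropylsilyloxy)phenyl]acetyl}oxazolidin-2-one | O=C1OC[C@H](Cc2ccccc2)N1C(=O)Cc1ccc(O[Si](C(C)C)(C(C)C)C(C)C)cc1OCc1ccccc1
A2 | direct plan | 2-(allyloxy)-5-bromo-4-(triisopropylsilyloxy)benzaldehyde | O=Cc1cc(Br)c(O[Si](C(C)C)(C(C)C)C(C)C)cc1OCC=C
A3 | direct plan | (S)-4-benzyl-3-{(2S,3S)-3-[2-(allyloxy)-5-bromo-4-(triisopropylsilyloxy)phenyl]-2-[2-(benzyloxy)-4-(triisopropylsilyloxy)phenyl]-3-hydroxypropanoyl}oxazolidin-2-one | O=C1OC[C@H](Cc2ccccc2)N1C(=O)[C@@H](c1ccc(O[Si](C(C)C)(C(C)C)C(C)C)cc1OCc1ccccc1)[C@H](O)c1cc(Br)c(O[Si](C(C)C)(C(C)C)C(C)C)cc1OCC=C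
A4 | direct plan | (3R)-6-bromo-3-[2,2-dimethyl-5-(triisopropylsilyloxy)-2H-chromen-8-yl]-7-(triisopropylsilyloxy)chromane | Brc1cc2c(cc1O[Si](C(C)C)(C(C)C)C(C)C)OC[C@@H](c1ccc(O[Si](C(C)C)(C(C)C)C(C)C)c3c1OC(C)(C)C=C3)C2
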